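**Plan**
- Retrosynthesis: the two C–O bonds of the 1,4-dioxane (O-2/C-1 and O-3/C-5) are cut first, giving pristimerin (reacting as its o-quinone tautomer) and a guaia-1(5),3,11-triene that carries a triflate on C-3. The diene is then cut at C-4=C-5 (aldol), C-1–C-2 (enolate alkylation) and at C-1 itself (one inserted carbon).
- Enabling feature: the seven-membered ring C-1, C-5, C-6, C-7, C-8, C-9, C-10 is the ring of dihydrocarvone plus one carbon (C-1) between the carbonyl carbon (C-5) and the methyl-bearing carbon (C-10). A carbenoid ring enlargement in which that more substituted carbon migrates leaves the enolate on C-1, exactly where the cyclopentene must be fused.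
- Forward order: six-membered ring, then seven-membered ring with the C4 side chain (one flask), then 1,4-diketone, then cyclopentenone, then cyclopentadienyl triflate. The hetero-Diels–Alder reaction closes the dioxane, and the triflate (which steers the cycloaddition to C-1=C-5) is removed last.
- Stereochemistry: C-7 and C-10 come from (S)-carvone (C-10 migrates with retention). C-1 and C-5 are set by cycloaddition anti to Me-14. C-8 of the triterpene is set by α-face protonation during tautomerisation. All other triterpene centres come from pristimerin.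

Key step: step 3

Remark: guaiane numbering is used for the sesquiterpene (C-1/C-5 ring fusion, Me-15 on C-4, Me-14 on C-10, isopropenyl on C-7) and friedelane numbering for the triterpene.
Remark: pristimerin is assumed to react through its o-quinone tautomer (proton moved from O-3 to C-8), as the 6-ene/8-H pattern of the target requires.
Remark: the carbinol carbon of 3 and guaiane C-1 in 6–9 are carried as epimer mixtures and left undefined in the SMILES, because both become sp2 later.

Step 1
Reactants: 1 (S)-(+)-carvone
Product: 2 (2S,5S)-2-methyl-5-(prop-1-en-2-yl)cyclohexan-1-one (trans-dihydrocarvone)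
Conditions: LiBH(s-Bu)3, THF, −78 °C; H2O; then NaOMe (cat.), MeOH, rt; chromatography
Reagents that add atoms: none
Why: Conjugate (1,4) hydride reduction of the β-unsubstituted enone by the bulky borohydride, followed by base equilibration that places the new C-2 methyl equatorial and trans to the isopropenyl group (thermodynamic control), should give the (2S,5S) ketone.

Step 2
Reactants: 2 (2S,5S)-dihydrocarvone
Product: 3 (2S,5S)-1-(dibromomethyl)-2-methyl-5-(prop-1-en-2-yl)cyclohexan-1-ol (C-1 epimers)
Conditions: CH2Br2, LiN(c-C6H11)2, THF, −78 °C; H2O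
Reagents that add atoms: dibromomethane, BrCBr
Why: Dibromomethyllithium generated in the presence of the ketone adds 1,2 to the carbonyl group (halomethyllithium carbonyl addition); the new carbinol centre forms as an epimer mixture and is destroyed in step 3.

Step 3
Reactants: 3 dibromomethyl carbinol
Product: 6 (3S,6S)-2-(but-2-yn-1-yl)-3-methyl-6-(prop-1-en-2-yl)cycloheptan-1-one (C-2 epimers), via lithium β-oxido carbenoid 4 (not isolated), via lithium enolate 5 (not isolated)
Conditions: n-BuLi (2.1 equiv), THF, −78 → −20 °C; then DMPU, 1-bromobut-2-yne, −78 → 0 °C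
Reagents that add atoms: 1-bromobut-2-yne, CC#CCBr
Why: Deprotonation and bromine–lithium exchange give the lithium β-oxido carbenoid 4, in which a ring C–C bond anti to the leaving bromide migrates to the carbenoid carbon with loss of LiBr, so that the six-membered ring becomes seven-membered and the lithium enolate 5 has its double bond on the inserted carbon. The closest known reaction type is the β-oxido carbenoid ring enlargement of cycloalkanones (the carbenoid counterpart of the Tiffeneau–Demjanov homologation), followed by alkylation of a regio-defined lithium enolate. No ring is closed: the ring is enlarged from six to seven atoms by a 1,2-shift, and the side chain is attached by SN2 C-alkylation. The step needs migration of the methyl-bearing carbon and not of the CH2 carbon; the higher migratory aptitude of the more substituted, more electron-rich carbon toward the electrophilic carbenoid centre should secure this, and it migrates with retention, so the (S)-methyl centre ends β to the ketone where it cannot epimerise. The new centre C-2 (guaiane C-1) forms without control and is inconsequential because it becomes sp2 in step 6. Alkylation should occur only at the inserted carbon because the enolate is formed regiospecifically and is trapped at low temperature before it can equilibrate.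

Step 4
Reactants: 6 alkynyl cycloheptanone
Product: 7 (3S,6S)-3-methyl-2-(2-oxobutyl)-6-(prop-1-en-2-yl)cycloheptan-1-one (C-2 epimers)
Conditions: Ph3PAuNTf2 (2 mol %), 1,4-dioxane/H2O, 60 °C
Reagents that add atoms: water, O
Why: Gold-catalysed alkyne hydration in which the ring ketone oxygen attacks the activated triple bond in a 5-exo-dig sense (anchimeric assistance) should place the new carbonyl on the alkyne carbon nearer the ring and give the 1,4-diketone, the 1,1-disubstituted olefin being far less reactive toward the cationic gold catalyst.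

Step 5
Reactants: 7 1,4-diketone
Product: 8 (5S,8S)-3,8-dimethyl-5-(prop-1-en-2-yl)-4,5,6,7,8,8a-hexahydroazulen-2(1H)-one (C-8a epimers), i.e. (7S,10S)-guaia-4,11-dien-3-one
Conditions: KOH, EtOH, 70 °C
Reagents that add atoms: none
Why: Intramolecular aldol condensation of the 1,4-diketone (the classical cyclopentenone annulation) should close the five-membered ring by attack of the ethyl-ketone CH2 enolate on the ring carbonyl and dehydrate to the tetrasubstituted C-4=C-5 enone, the other possible aldols leading only to three-membered or bridged rings and C-7 and C-10 carrying no enolisable hydrogen.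

Step 6
Reactants: 8 bicyclic enone
Product: 10 (5S,8S)-3,8-dimethyl-5-(prop-1-en-2-yl)-1,4,5,6,7,8-hexahydroazulen-2-yl trifluoromethanesulfonate, i.e. (7S,10S)-guaia-1(5),3,11-trien-3-yl triflate, via cross-conjugated triflate 9 (not isolated)
Conditions: KN(SiMe3)2, THF, −78 °C; PhNTf2, −78 °C → rt; then 40 °C
Reagents that add atoms: N-phenylbis(trifluoromethanesulfonimide), O=S(=O)(N(c1ccccc1)S(=O)(=O)C(F)(F)F)C(F)(F)F
Why: Kinetic α′-deprotonation at C-2 and O-triflation (enol triflate formation) give the cross-conjugated cyclopentadienyl triflate 9, which by suprafacial 1,5-hydrogen shifts should relax to the most substituted 1(5),3-diene isomer 10, in which C-1 has become sp2 and no new stereocentre exists.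

Step 7
Reactants: 10 dienyl triflate; 11 pristimerin
Product: 13 hetero-Diels–Alder adduct triflate (the 3-trifluoromethanesulfonyloxy derivative of 14), via o-quinone tautomer 12 (not isolated)
Conditions: Et3N (10 mol %), toluene, 40 °C, dark, Ar
Reagents that add atoms: none
Why: Amine-mediated tautomerisation of the hydroxy quinone methide (proton delivered to C-8 on the α-face, away from the β-methyls on C-9 and C-14) should give the o-quinone 12, whose O=C–C=O unit adds as an electron-poor heterodiene to the electron-rich tetrasubstituted C-1=C-5 olefin of 10 in an inverse-electron-demand hetero-Diels–Alder reaction that re-aromatises ring A; the triflate deactivates and shields C-3=C-4, bonding should start at the diene terminus C-1 with the less hindered O-2 (flanked by H-1, whereas O-3 is flanked by Me-23), and both C–O bonds form on the face anti to Me-14, which sets C-1 and C-5.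

Step 8
Reactants: 13 adduct triflate
Product: 14 CNP0287532.3 (target)
Conditions: Pd(OAc)2 (5 mol %), PPh3 (10 mol %), HCO2H, n-Bu3N, DMF, 50 °C
Reagents that add atoms: none
Why: Oxidative addition of zerovalent palladium into the vinyl C–OTf bond, formate-to-hydride exchange with loss of CO2 and reductive elimination (palladium-catalysed hydrogenolysis of an enol triflate) should replace the triflate by hydrogen without moving the C-3=C-4 double bond or touching a stereocentre.

**Compound list**
1 | (S)-(+)-carvone, (5S)-2-methyl-5-(prop-1-en-2-yl)cyclohex-2-en-1-one | CC1=CC[C@@H](CC1=O)C(C)=C | starting material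
2 | (2S,5S)-2-methyl-5-(prop-1-en-2-yl)cyclohexan-1-one (trans-dihydrocarvone) | C[C@H]1CC[C@@H](CC1=O)C(C)=C | intermediate
3 | (2S,5S)-1-(dibromomethyl)-2-methyl-5-(prop-1-en-2-yl)cyclohexan-1-ol (C-1 epimers) | C[C@H]1CC[C@@H](CC1(O)C(Br)Br)C(C)=C | intermediate
4 | lithium (2S,5S)-1-[bromo(lithio)methyl]-2-methyl-5-(prop-1-en-2-yl)cyclohexan-1-olate (β-oxido carbenoid) | C[C@H]1CC[C@@H](CC1([O-])C(Br)[Li])C(C)=C.[Li+] | intermediate
5 | lithium (3S,6S)-3-methyl-6-(prop-1-en-2-yl)cyclohept-1-en-1-olate | C[C@H]1CC[C@@H](CC([O-])=C1)C(C)=C.[Li+] | intermediate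
6 | (3S,6S)-2-(but-2-yn-1-yl)-3-methyl-6-(prop-1-en-2-yl)cycloheptan-1-one (C-2 epimers) | C[C@H]1CC[C@@H](CC(=O)C1CC#CC)C(C)=C | intermediate
7 | (3S,6S)-3-methyl-2-(2-oxobutyl)-6-(prop-1-en-2-yl)cycloheptan-1-one (C-2 epimers) | C[C@H]1CC[C@@H](CC(=O)C1CC(=O)CC)C(C)=C | intermediate
8 | (5S,8S)-3,8-dimethyl-5-(prop-1-en-2-yl)-4,5,6,7,8,8a-hexahydroazulen-2(1H)-one (C-8a epimers); (7S,10S)-guaia-4,11-dien-3-one | C[C@H]1CC[C@@H](CC2=C(C)C(=O)CC12)C(C)=C | intermediate
9 | (5S,8S)-3,8-dimethyl-5-(prop-1-en-2-yl)-4,5,6,7,8,8a-hexahydroazulen-2-yl trifluoromethanesulfonate (cross-conjugated 2,4-diene isomer, C-8a epimers) | C[C@H]1CC[C@@H](CC2=C(C)C(OS(=O)(=O)C(F)(F)F)=CC12)C(C)=C | intermediate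
10 | (5S,8S)-3,8-dimethyl-5-(prop-1-en-2-yl)-1,4,5,6,7,8-hexahydroazulen-2-yl trifluoromethanesulfonate; (7S,10S)-guaia-1(5),3,11-trien-3-yl triflate | C[C@H]1CC[C@@H](CC2=C1CC(OS(=O)(=O)C(F)(F)F)=C2C)C(C)=C | intermediate
11 | pristimerin, methyl 3-hydroxy-2-oxo-24-nor-D:A-friedooleana-1(10),3,5,7-tetraen-29-oate | CC1=C(O)C(=O)C=C2C1=CC=C1[C@@]2(C)CC[C@@]2(C)[C@@H]3C[C@](C)(C(=O)OC)CC[C@]3(C)CC[C@]12C | starting material
12 | o-quinone tautomer of pristimerin, methyl (8α-H)-2,3-dioxo-24-nor-D:A-friedooleana-1(10),4,6-trien-29-oate | O=C1C(=O)C=C2C(=C1C)C=C[C@H]1[C@@]2(C)CC[C@@]2(C)[C@@H]3C[C@](C)(C(=O)OC)CC[C@]3(C)CC[C@]12C | intermediate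
13 | adduct triflate: 1,4-benzodioxane with O-2 of the triterpene on C-1 and O-3 on C-5 of the (1R,5R,7S,10S)-guaia-3,11-diene unit, OSO2CF3 on C-3; triterpene part 8α-H, 6-ene, aromatic ring A | C=C(C)[C@H]1CC[C@H](C)[C@]23CC(OS(=O)(=O)C(F)(F)F)=C(C)[C@@]2(C1)Oc1c(cc2c(c1C)C=C[C@H]1[C@@]2(C)CC[C@@]2(C)[C@@H]4C[C@](C)(C(=O)OC)CC[C@]4(C)CC[C@]12C)O3 | intermediate
14 | CNP0287532.3: methyl 2,3-[(1R,5R,7S,10S)-guaia-3,11-diene-1,5-diylbis(oxy)]-24-nor-D:A-friedooleana-1,3,5(10),6-tetraen-29-oate (8α-H; O-2 on C-1, O-3 on C-5; both oxygens anti to Me-14) | C=C(C)[C@H]1CC[C@H](C)[C@]23CC=C(C)[C@@]2(C1)Oc1c(cc2c(c1C)C=C[C@H]1[C@@]2(C)CC[C@@]2(C)[C@@H]4C[C@](C)(C(=O)OC)CC[C@]4(C)CC[C@]12C)O3 | target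

**Step count**
Total steps: 8. Longest linear sequence: 8 steps (1 to 14); pristimerin 11 enters at step 7.

**Steps most likely to fail**

Step 7. The o-quinone tautomer may build up too slowly for the triflate-deactivated diene. Self-addition of the quinone to the enol double bond of pristimerin, 1,5-hydrogen shifts in 10, or addition with the wrong orientation or on the wrong face could then compete. The fallback sets out from 8 and comes back at 14; it replaces the triflate by a less deactivating, bulkier iodide that is removed without palladium. Enone 8 is condensed with N2H4·H2O (Et3N, EtOH, 60 °C) to the hydrazone F1. Iodine and 1,1,3,3-tetramethylguanidine in THF (Barton vinyl iodide synthesis), followed by thermal equilibration, should give the dienyl iodide (5S,8S)-2-iodo-3,8-dimethyl-5-(prop-1-en-2-yl)-1,4,5,6,7,8-hexahydroazulene F2. Cycloaddition with 11 under the conditions of step 7 should give the 3-iodo analogue of the target F3. Radical deiodination (n-Bu3SnH, AIBN, benzene, 70 °C) then gives 14.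

Step 6. Equilibration may stop at a mixture of cyclopentadienyl triflate isomers, deprotonation may stray to C-6, or the triflate may dimerise or decompose on handling. The fallback sets out from 8 and comes back at 14; it avoids any cyclopentadiene. The extended enolate of 8 (KOt-Bu, t-BuOH) is protonated kinetically at C-4 (AcOH, −78 °C) to the deconjugated ketone guaia-1(5),11-dien-3-one F4. NaBH4 (MeOH, 0 °C) gives the homoallylic alcohol guaia-1(5),11-dien-3-ol F5. Its isolated tetrasubstituted olefin is combined with 11 as in step 7 to give the 3-hydroxy-3,4-dihydro analogue of the target F6. Syn-dehydration toward C-4 with methyl N-(triethylammoniosulfonyl)carbamate (Burgess reagent, benzene, 50 °C) then gives 14.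

Step 3. Capture of the ring-enlarged enolate by the propargylic bromide may be incomplete (proton transfer to product, double alkylation), and some migration of the CH2 carbon may occur. The fallback sets out from 3 and comes back at 7; it separates ring enlargement from C–C bond formation. Carbinol 3 is treated with n-BuLi (2.1 equiv, THF, −78 → −20 °C) and the enolate is quenched with Me3SiCl to give the trimethylsilyl enol ether F7. Lewis-acid-promoted conjugate addition to 2-nitrobut-1-ene (SnCl4, CH2Cl2, −78 °C) gives the trimethylsilyl nitronate F8, which is not isolated. Aqueous hydrolysis (Nef reaction) then gives the 1,4-diketone 7.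

**Further compounds**
F1 | step 7 | hydrazone of 8, (5S,8S)-2-hydrazinylidene-3,8-dimethyl-5-(prop-1-en-2-yl)-1,2,4,5,6,7,8,8a-octahydroazulene | C[C@H]1CC[C@@H](CC2=C(C)C(=NN)CC12)C(C)=C
F2 | step 7 | (5S,8S)-2-iodo-3,8-dimethyl-5-(prop-1-en-2-yl)-1,4,5,6,7,8-hexahydroazulene | C[C@H]1CC[C@@H](CC2=C1CC(I)=C2C)C(C)=C
F3 | step 7 | 3-iodo analogue of 14 (iodine on C-3 of the guaiane unit) | C=C(C)[C@H]1CC[C@H](C)[C@]23CC(I)=C(C)[C@@]2(C1)Oc1c(cc2c(c1C)C=C[C@H]1[C@@]2(C)CC[C@@]2(C)[C@@H]4C[C@](C)(C(=O)OC)CC[C@]4(C)CC[C@]12C)O3
F4 | step 6 | (5S,8S)-3,8-dimethyl-5-(prop-1-en-2-yl)-3,4,5,6,7,8-hexahydroazulen-2(1H)-one (guaia-1(5),11-dien-3-one, C-4 epimers) | C[C@H]1CC[C@@H](CC2=C1CC(=O)C2C)C(C)=C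
F5 | step 6 | (5S,8S)-3,8-dimethyl-5-(prop-1-en-2-yl)-1,2,3,4,5,6,7,8-octahydroazulen-2-ol (guaia-1(5),11-dien-3-ol, C-3 and C-4 epimers) | C[C@H]1CC[C@@H](CC2=C1CC(O)C2C)C(C)=C
F6 | step 6 | 3-hydroxy-3,4-dihydro analogue of 14 (C-3 and C-4 epimers) | C=C(C)[C@H]1CC[C@H](C)[C@]23CC(O)C(C)[C@@]2(C1)Oc1c(cc2c(c1C)C=C[C@H]1[C@@]2(C)CC[C@@]2(C)[C@@H]4C[C@](C)(C(=O)OC)CC[C@]4(C)CC[C@]12C)O3
F7 | step 3 | trimethyl{[(3S,6S)-3-methyl-6-(prop-1-en-2-yl)cyclohept-1-en-1-yl]oxy}silane | C[C@H]1CC[C@@H](CC(O[Si](C)(C)C)=C1)C(C)=C
F8 | step 3 | trimethylsilyl nitronate of (3S,6S)-3-methyl-2-(2-nitrobutyl)-6-(prop-1-en-2-yl)cycloheptan-1-one | C[C@H]1CC[C@@H](CC(=O)C1CC(CC)=[N+]([O-])O[Si](C)(C)C)C(C)=C
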